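**Retrosynthetic overview**
- The C15 acid is freed last from its methyl ester. The 6β-acetate comes from α-face hydride reduction of a 6-ketone followed by acetylation; the 7α-isovalerate comes from Mitsunobu inversion of a 7β-alcohol.
- The 6,7-dioxygenation is traced back to a 7-oxo-8-ene (C6 hydroxylation of its kinetic enolate, Luche reduction at C7).
- Key disconnection C11–C12: the C11 carbanion of a 7-oxo-8-en-12-oate (vinylogous β-keto ester, CO2Me as traceless activator) is joined to methyl (E)-4-bromo-3-methylbut-2-enoate, used as a vinylogous enolonium (a4) equivalent. Two natively nucleophilic carbons are united and the 13E alkene arrives intact; Krapcho decarboxylation follows.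
- The vinylogous β-keto ester comes from (+)-sclareolide by lactone methanolysis/dehydration and allylic oxidation at C7.
- Ring order: no ring is built. Rings A and B (C5, C10 stereocentres) are carried intact from sclareolide; only its lactone ring is opened.

Assumption: labdane numbering is used throughout, and commercial methyl (E)-4-bromo-3-methylbut-2-enoate is taken as the geometrically pure E isomer.

**Route**

Step 1
Reactants: 1 (+)-sclareolide
Product: 3 methyl 13,14,15,16-tetranorlabd-8-en-12-oate, via hydroxy ester 2 (not isolated)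
Conditions: conc. H2SO4, MeOH, reflux
Reagents that add atoms: methanol, CO
Why: Acid-catalysed lactone methanolysis followed by E1 dehydration of the tertiary C8 alcohol gives the thermodynamic tetrasubstituted 8(9)-alkene (minor 7-ene and 8(17)-ene isomers are removed after step 2), with C5 and C10 carried unchanged from sclareolide.

Step 2
Reactants: 3 methyl 13,14,15,16-tetranorlabd-8-en-12-oate
Product: 4 methyl 7-oxo-13,14,15,16-tetranorlabd-8-en-12-oate
Conditions: CrO3, 3,5-dimethylpyrazole, CH2Cl2, −20 °C
Reagents that add atoms: chromium trioxide CrO3, O=[Cr](=O)=O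
Why: Allylic oxidation with the CrO3–3,5-dimethylpyrazole complex converts the ring allylic CH2 (C7) of the 8(9)-ene into the conjugated ketone, giving a vinylogous β-keto ester whose C11–H is now acidic.

Step 3
Reactants: 4 methyl 7-oxo-13,14,15,16-tetranorlabd-8-en-12-oate; 5 methyl (E)-4-bromo-3-methylbut-2-enoate
Product: 7 methyl (13E)-11-(methoxycarbonyl)-7-oxolabda-8,13-dien-15-oate (C11 epimers), via potassium dienolate 6 (not isolated)
Conditions: KOC(CH3)3, THF, 0 °C; then 5, 0 °C to rt
Reagents that add atoms: none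
Why: Enolate alkylation of a vinylogous β-keto ester (an α-methyl Hagemann-type ester, which alkylates at the ester-bearing γ-carbon C11 because C8 is fully substituted) by SN2 on the γ-bromo enoate 5 acting as a vinylogous enolonium equivalent, so two natively nucleophilic carbons (C11 and C12) are joined and the 13E geometry comes in with the reagent; the new C11 stereocentre is removed in step 4.

Step 4
Reactants: 7 methyl (13E)-11-(methoxycarbonyl)-7-oxolabda-8,13-dien-15-oate (C11 epimers)
Product: 8 methyl (13E)-7-oxolabda-8,13-dien-15-oate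
Conditions: LiCl, H2O, DMSO, 130 °C
Reagents that add atoms: none
Why: Krapcho dealkoxycarbonylation, in which chloride demethylates the activated C11 ester, the vinylogous β-keto carboxylate loses CO2 and the dienolate is reprotonated to the conjugated tetrasubstituted enone, while the unactivated C15 methyl ester and the 13E alkene are untouched.

Step 5
Reactants: 8 methyl (13E)-7-oxolabda-8,13-dien-15-oate
Product: 10 methyl (13E)-6α-hydroxy-7-oxolabda-8,13-dien-15-oate, via lithium enolate 9 (not isolated)
Conditions: LiN(SiMe3)2, THF, −78 °C; 2-(phenylsulfonyl)-3-phenyloxaziridine, −78 °C; then H2O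
Reagents that add atoms: 2-(phenylsulfonyl)-3-phenyloxaziridine (Davis oxaziridine), O=S(=O)(N1OC1c1ccccc1)c1ccccc1
Why: Kinetic deprotonation of the enone at C6 and Davis enolate hydroxylation from the open α face install the C6 oxygen, whose configuration is inconsequential because C6 is re-set in steps 8 and 9.

Step 6
Reactants: 10 methyl (13E)-6α-hydroxy-7-oxolabda-8,13-dien-15-oate
Product: 11 methyl (13E)-6α,7β-dihydroxylabda-8,13-dien-15-oate
Conditions: NaBH4, CeCl3·7H2O, MeOH, −78 to 0 °C
Reagents that add atoms: none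
Why: Luche 1,2-reduction, with axial hydride attack from the α face of the C7 carbonyl giving the equatorial 7β-alcohol without touching the enoate.

Step 7
Reactants: 11 methyl (13E)-6α,7β-dihydroxylabda-8,13-dien-15-oate; 12 3-methylbutanoic acid (isovaleric acid)
Product: 13 methyl (13E)-6α-hydroxy-7α-(3-methylbutanoyloxy)labda-8,13-dien-15-oate
Conditions: PPh3, DIAD, THF, 0 °C to rt
Reagents that add atoms: none
Why: Mitsunobu esterification inverts the more reactive allylic C7 alcohol by SN2 (α-face attack of isovalerate on the oxyphosphonium), setting 7α; the hindered 6-OH is not activated, the rigid trans-diequatorial diol cannot close to an epoxide and SN2′ at the fully substituted C9 is blocked.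

Step 8
Reactants: 13 methyl (13E)-6α-hydroxy-7α-(3-methylbutanoyloxy)labda-8,13-dien-15-oate
Product: 14 methyl (13E)-7α-(3-methylbutanoyloxy)-6-oxolabda-8,13-dien-15-oate
Conditions: Dess–Martin periodinane, pyridine, CH2Cl2, 0 °C to rt
Reagents that add atoms: none
Why: Dess–Martin oxidation of the remaining secondary alcohol gives the 6-ketone under buffered, near-neutral conditions that do not epimerise C5 or C7.

Step 9
Reactants: 14 methyl (13E)-7α-(3-methylbutanoyloxy)-6-oxolabda-8,13-dien-15-oate
Product: 15 methyl (13E)-6β-hydroxy-7α-(3-methylbutanoyloxy)labda-8,13-dien-15-oate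
Conditions: NaBH4, CeCl3·7H2O, MeOH, −78 °C
Reagents that add atoms: none
Why: Luche-type hydride reduction of the 6-ketone occurs from the α face because the β face is blocked by the syn-axial C10 and 4β methyl groups, giving the axial 6β-alcohol, which is trans-diaxial to the 7α-ester so no acyl migration can occur.

Step 10
Reactants: 15 methyl (13E)-6β-hydroxy-7α-(3-methylbutanoyloxy)labda-8,13-dien-15-oate
Product: 16 methyl (13E)-6β-acetoxy-7α-(3-methylbutanoyloxy)labda-8,13-dien-15-oate
Conditions: Ac2O, DMAP, pyridine, 50 °C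
Reagents that add atoms: acetic anhydride, CC(=O)OC(C)=O
Why: DMAP-catalysed acylation forces acetylation of the hindered axial 6β-alcohol without affecting any stereocentre.

Step 11
Reactants: 16 methyl (13E)-6β-acetoxy-7α-(3-methylbutanoyloxy)labda-8,13-dien-15-oate
Product: 18 (13E)-6β-acetoxy-7α-(3-methylbutanoyloxy)labda-8,13-dien-15-oic acid (CNP0328312.2), via lithium carboxylate 17 (not isolated)
Conditions: LiI, EtOAc, reflux; then 1 M HCl
Reagents that add atoms: none
Why: Nucleophilic ester cleavage (SN2 attack of iodide on the O-methyl group) frees the C15 acid, while the acetate and isovalerate, being esters of hindered secondary alcohols, cannot be dealkylated this way.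

**Compound list**

1 | (+)-sclareolide, (3aR,5aS,9aS,9bR)-3a,6,6,9a-tetramethyldecahydronaphtho[2,1-b]furan-2(1H)-one | C1C[C@@]3(C)OC(=O)C[C@@H]3[C@@]2(C)CCCC(C)(C)[C@H]12 | starting material
2 | methyl 8α-hydroxy-13,14,15,16-tetranorlabdan-12-oate (not isolated) | C1C[C@@](C)(O)[C@H](CC(=O)OC)[C@@]2(C)CCCC(C)(C)[C@H]12 | intermediate
3 | methyl 13,14,15,16-tetranorlabd-8-en-12-oate | C1CC(C)=C(CC(=O)OC)[C@@]2(C)CCCC(C)(C)[C@H]12 | intermediate
4 | methyl 7-oxo-13,14,15,16-tetranorlabd-8-en-12-oate | C1C(=O)C(C)=C(CC(=O)OC)[C@@]2(C)CCCC(C)(C)[C@H]12 | intermediate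
5 | methyl (E)-4-bromo-3-methylbut-2-enoate | BrC/C(C)=C/C(=O)OC | starting material
6 | potassium dienolate of 4, drawn as the C11 carbanion (not isolated) | C1C(=O)C(C)=C([CH-]C(=O)OC)[C@@]2(C)CCCC(C)(C)[C@H]12.[K+] | intermediate
7 | methyl (13E)-11-(methoxycarbonyl)-7-oxolabda-8,13-dien-15-oate (C11 epimers) | C1C(=O)C(C)=C(C(C/C(C)=C/C(=O)OC)C(=O)OC)[C@@]2(C)CCCC(C)(C)[C@H]12 | intermediate
8 | methyl (13E)-7-oxolabda-8,13-dien-15-oate | C1C(=O)C(C)=C(CC/C(C)=C/C(=O)OC)[C@@]2(C)CCCC(C)(C)[C@H]12 | intermediate
9 | lithium C6 enolate of 8 (not isolated) | C1=C([O-])C(C)=C(CC/C(C)=C/C(=O)OC)[C@@]2(C)CCCC(C)(C)[C@H]12.[Li+] | intermediate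
10 | methyl (13E)-6α-hydroxy-7-oxolabda-8,13-dien-15-oate | O[C@H]1C(=O)C(C)=C(CC/C(C)=C/C(=O)OC)[C@@]2(C)CCCC(C)(C)[C@H]12 | intermediate
11 | methyl (13E)-6α,7β-dihydroxylabda-8,13-dien-15-oate | O[C@H]1[C@H](O)C(C)=C(CC/C(C)=C/C(=O)OC)[C@@]2(C)CCCC(C)(C)[C@H]12 | intermediate
12 | 3-methylbutanoic acid (isovaleric acid) | CC(C)CC(=O)O | starting material
13 | methyl (13E)-6α-hydroxy-7α-(3-methylbutanoyloxy)labda-8,13-dien-15-oate | O[C@H]1[C@@H](OC(=O)CC(C)C)C(C)=C(CC/C(C)=C/C(=O)OC)[C@@]2(C)CCCC(C)(C)[C@H]12 | intermediate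
14 | methyl (13E)-7α-(3-methylbutanoyloxy)-6-oxolabda-8,13-dien-15-oate | O=C1[C@@H](OC(=O)CC(C)C)C(C)=C(CC/C(C)=C/C(=O)OC)[C@@]2(C)CCCC(C)(C)[C@H]12 | intermediate
15 | methyl (13E)-6β-hydroxy-7α-(3-methylbutanoyloxy)labda-8,13-dien-15-oate | O[C@@H]1[C@@H](OC(=O)CC(C)C)C(C)=C(CC/C(C)=C/C(=O)OC)[C@@]2(C)CCCC(C)(C)[C@H]12 | intermediate
16 | methyl (13E)-6β-acetoxy-7α-(3-methylbutanoyloxy)labda-8,13-dien-15-oate | CC(=O)O[C@@H]1[C@@H](OC(=O)CC(C)C)C(C)=C(CC/C(C)=C/C(=O)OC)[C@@]2(C)CCCC(C)(C)[C@H]12 | intermediate
17 | lithium (13E)-6β-acetoxy-7α-(3-methylbutanoyloxy)labda-8,13-dien-15-oate (not isolated) | CC(=O)O[C@@H]1[C@@H](OC(=O)CC(C)C)C(C)=C(CC/C(C)=C/C(=O)[O-])[C@@]2(C)CCCC(C)(C)[C@H]12.[Li+] | intermediate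
18 | (5S,6S,7S,10S,13E)-6β-acetoxy-7α-(3-methylbutanoyloxy)labda-8,13-dien-15-oic acid (CNP0328312.2) | CC(=O)O[C@@H]1[C@@H](OC(=O)CC(C)C)C(C)=C(CC/C(C)=C/C(=O)O)[C@@]2(C)CCCC(C)(C)[C@H]12 | target

**Totals**

Total step count: 11. Longest linear sequence: 11 steps (1 to 18).

**Steps most likely to fail, with fallbacks**

Step 3 (key alkylation). The dienolate 6 is ambident and could alkylate at C8 or on oxygen, and bromide 5 could react by SN2′ or cyclopropanation. The fallback reverses the order of alkylation and oxidation so that only a simple ester enolate is involved. It sets out from 3: deprotonation with LiN(iPr)2 in THF at −78 °C and alkylation of the ester α-carbon C11 with 5 gives methyl (13E)-11-(methoxycarbonyl)labda-8,13-dien-15-oate F1. Allylic oxidation of F1 at C7 with CrO3 and 3,5-dimethylpyrazole then creates the vinylogous β-keto ester after the C–C bond is already in place, and the route is rejoined at 7.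

Step 5 (C6 hydroxylation). The amide base may deprotonate the γ-position C11 instead of C6. The fallback uses a radical acetoxylation that is specific for the saturated α-position of enones. It sets out from 8: Mn(OAc)3·2H2O in refluxing benzene gives methyl (13E)-6α-acetoxy-7-oxolabda-8,13-dien-15-oate F2. Luche reduction (NaBH4, CeCl3·7H2O, MeOH) gives methyl (13E)-6α-acetoxy-7β-hydroxylabda-8,13-dien-15-oate F3. Methanolysis of the acetate with K2CO3 in MeOH at 0 °C returns to the route at 11.

Step 7 (Mitsunobu inversion). The hindered allylic alcohol may eliminate, ionise or fail to react with the weakly acidic isovaleric acid. The fallback sets C7 by enolate hydroxylation instead of SN2 inversion. It sets out from 11: BF3·OEt2 in CH2Cl2 at −40 °C ionises the allylic C7–OH and the axial H6 migrates (semipinacol 1,2-hydride shift) to give methyl (13E)-6-oxolabda-8,13-dien-15-oate F4. Deprotonation at the doubly activated C7 with KN(SiMe3)2 in THF at −78 °C and Davis oxaziridine hydroxylation from the α face (axial attack) gives methyl (13E)-7α-hydroxy-6-oxolabda-8,13-dien-15-oate F5. Acylation with isovaleryl chloride, pyridine and DMAP returns to the route at 14.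

Further compounds
F1 | step 3 | methyl (13E)-11-(methoxycarbonyl)labda-8,13-dien-15-oate (C11 epimers) | C1CC(C)=C(C(C/C(C)=C/C(=O)OC)C(=O)OC)[C@@]2(C)CCCC(C)(C)[C@H]12
F2 | step 5 | methyl (13E)-6α-acetoxy-7-oxolabda-8,13-dien-15-oate | CC(=O)O[C@H]1C(=O)C(C)=C(CC/C(C)=C/C(=O)OC)[C@@]2(C)CCCC(C)(C)[C@H]12
F3 | step 5 | methyl (13E)-6α-acetoxy-7β-hydroxylabda-8,13-dien-15-oate | CC(=O)O[C@H]1[C@H](O)C(C)=C(CC/C(C)=C/C(=O)OC)[C@@]2(C)CCCC(C)(C)[C@H]12
F4 | step 7 | methyl (13E)-6-oxolabda-8,13-dien-15-oate | O=C1CC(C)=C(CC/C(C)=C/C(=O)OC)[C@@]2(C)CCCC(C)(C)[C@H]12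
F5 | step 7 | methyl (13E)-7α-hydroxy-6-oxolabda-8,13-dien-15-oate | O=C1[C@@H](O)C(C)=C(CC/C(C)=C/C(=O)OC)[C@@]2(C)CCCC(C)(C)[C@H]12
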